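**Retrosynthetic overview**

1. Labels: C1 (CH–O), C2 (CH2), C3 (quaternary C–CH3), C4 (CH2), C5 (C=O), C6 (C(CH3)–O), C7 and C8 (CH2), C9=C10 (C10 bears isopropyl); ring A is the cyclopentene C1–C2–C3–C9–C10 and ring B the seven-membered ring C3–C4–C5–C6–C7–C8–C9. The plan rests on C3, a hydrogen-free quaternary carbon bonded directly to the alkene carbon C9 and separated from the C5 carbonyl only by C4.
2. Both angelates are removed last, each coming from one batch of a preformed angeloyl mixed anhydride; ring B is opened at C5–C6 (carbene-catalysed aldehyde-to-ketone benzoin), leaving a C5 aldehyde and a C6 methyl ketone on ring A.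
3. Ring A is opened at C3–C9: enantioselective 5-exo Heck cyclisation of a Z-alkenyl iodide (C9–I) onto the C3=C4 allylic alcohol, the unsaturation ending at C5 as the aldehyde.
4. The iodide comes from anti-carbomagnesiation (isopropyl to C10) and iodination of a (1S)-propargylic alcohol, made by acetylide addition (C1–C10), oxidation and asymmetric ynone reduction; C3=C4 comes from methylalumination of an alkyne.
5. Ring order: ring A (step 13), then ring B (step 15).

Key step: step 13

Assumption: the target has C1–O, C3–CH3 and C6–O on one face (1S,3R,6S in the labels above); step 13 is written for the matched BINAP enantiomer, to be established in a pilot run; the (5aS,10bR)-triazolium salt in step 15 is taken as the matched enantiomer, and the mirror-image salt would be used if a pilot run shows the opposite sense.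

**Route**

Step 1
Reactants: 1 but-3-yn-1-ol
Product: 2 tert-butyl(but-3-yn-1-yloxy)dimethylsilane
Conditions: TBSCl, imidazole, DMF, 0 °C→rt
Reagents that add atoms: tert-butyldimethylsilyl chloride, CC(C)(C)[Si](C)(C)Cl
Why: Standard silyl ether formation on a primary alcohol masks the future C1 oxygen for the organoaluminium step.

Step 2
Reactants: 2 tert-butyl(but-3-yn-1-yloxy)dimethylsilane
Product: 4 (E)-5-[(tert-butyldimethylsilyl)oxy]-3-methylpent-2-en-1-ol, via E-alkenyldimethylalane 3 (not isolated)
Conditions: AlMe3 (2.5 equiv), Cp2ZrCl2 (0.25 equiv), CH2Cl2, 0 °C→rt; then (CH2O)n, THF, 0 °C→rt; aq. KNaC4H4O6 work-up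
Reagents that add atoms: trimethylaluminium, C[Al](C)C; paraformaldehyde (as formaldehyde), C=O
Why: Negishi zirconium-catalysed carboalumination adds methyl and aluminium syn across the terminal alkyne with methyl on the internal carbon (C3), and hydroxymethylation of the C–Al bond with retention fixes the E geometry of C3=C4 and installs C5.

Step 3
Reactants: 4 (E)-5-[(tert-butyldimethylsilyl)oxy]-3-methylpent-2-en-1-ol
Product: 5 (E)-tert-butyl({5-[(4-methoxybenzyl)oxy]-3-methylpent-3-en-1-yl}oxy)dimethylsilane
Conditions: NaH, 4-methoxybenzyl chloride, Bu4NI (cat.), THF, 0 °C→rt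
Reagents that add atoms: 4-methoxybenzyl chloride, COc1ccc(CCl)cc1
Why: Williamson etherification of the primary allylic alkoxide gives a C5 protecting group that can later be removed oxidatively without touching silyl ethers or the ketal.

Step 4
Reactants: 5 (E)-tert-butyl({5-[(4-methoxybenzyl)oxy]-3-methylpent-3-en-1-yl}oxy)dimethylsilane
Product: 6 (E)-5-[(4-methoxybenzyl)oxy]-3-methylpent-3-en-1-ol
Conditions: Bu4NF, THF, 0 °C→rt
Reagents that add atoms: none
Why: Fluoride-mediated desilylation frees the primary C1 hydroxyl and leaves the benzylic ether and the alkene untouched.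

Step 5
Reactants: 6 (E)-5-[(4-methoxybenzyl)oxy]-3-methylpent-3-en-1-ol
Product: 7 (E)-5-[(4-methoxybenzyl)oxy]-3-methylpent-3-enal
Conditions: Dess–Martin periodinane, NaHCO3, CH2Cl2, 0 °C; crude aldehyde used at once
Reagents that add atoms: none
Why: Dess–Martin oxidation under bicarbonate buffer gives the β,γ-unsaturated aldehyde without the acid or amine base that would move C3=C4 into conjugation.

Step 6
Reactants: 8 hex-5-yn-2-one
Product: 9 2-(but-3-yn-1-yl)-2-methyl-1,3-dioxolane
Conditions: ethylene glycol, p-TsOH·H2O (cat.), benzene, reflux, Dean–Stark trap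
Reagents that add atoms: ethane-1,2-diol, OCCO
Why: Acid-catalysed ketalisation with azeotropic removal of water protects the C6 ketone against the organolithium and Grignard steps.

Step 7
Reactants: 9 2-(but-3-yn-1-yl)-2-methyl-1,3-dioxolane; 7 (E)-5-[(4-methoxybenzyl)oxy]-3-methylpent-3-enal
Product: 11 racemic (E)-1-[(4-methoxybenzyl)oxy]-3-methyl-9-(2-methyl-1,3-dioxolan-2-yl)non-2-en-6-yn-5-ol, via lithium acetylide 10 (not isolated)
Conditions: 9, n-BuLi, THF, −78 °C; then 7, −78 °C; H2O quench
Reagents that add atoms: none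
Why: 1,2-Addition of a lithium acetylide to an aldehyde at −78 °C outruns enolisation, so the C1–C10 bond forms without isomerising the skipped alkene; C1 is racemic here and its configuration is set in steps 8 and 9, because amine-mediated asymmetric alkynylation would put this aldehyde at risk.

Step 8
Reactants: 11 racemic propargylic alcohol
Product: 12 (E)-1-[(4-methoxybenzyl)oxy]-3-methyl-9-(2-methyl-1,3-dioxolan-2-yl)non-2-en-6-yn-5-one
Conditions: Dess–Martin periodinane, NaHCO3, CH2Cl2, 0 °C
Reagents that add atoms: none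
Why: Dess–Martin oxidation of a propargylic alcohol gives the ynone under buffered, cold conditions that should leave the doubly activated C2 methylene in place.

Step 9
Reactants: 12 ynone
Product: 13 (2E,5S)-1-[(4-methoxybenzyl)oxy]-3-methyl-9-(2-methyl-1,3-dioxolan-2-yl)non-2-en-6-yn-5-ol
Conditions: Ru(p-cymene)[(S,S)-TsNCH(Ph)CH(Ph)NH] (2 mol %), i-PrOH, rt
Reagents that add atoms: none
Why: Noyori asymmetric transfer hydrogenation of an alkynyl ketone under base-free conditions; the ruthenium hydride and ligand N–H deliver hydrogen to one carbonyl face with the alkyne in the aryl-like position, so the (S,S)-ligand should give the (S)-carbinol at C1.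

Step 10
Reactants: 13 (S)-propargylic alcohol; 14 isopropylmagnesium chloride
Product: 16 (2E,5S,6Z)-7-iodo-1-[(4-methoxybenzyl)oxy]-3-methyl-9-(2-methyl-1,3-dioxolan-2-yl)-6-(propan-2-yl)nona-2,6-dien-5-ol, via magnesium chelate 15 (not isolated)
Conditions: 14 (3 equiv), CuI (20 mol %), THF–toluene, −20 °C→rt; then I2 (2.2 equiv), THF, −78 °C→−20 °C; aq. Na2S2O3
Reagents that add atoms: iodine, II
Why: CuI-catalysed, alkoxide-directed anti-carbomagnesiation of a propargylic alcohol places isopropyl on the alkyne carbon next to the carbinol (C10) and magnesium on C9 inside a five-membered chelate, so iodinolysis with retention gives the iodide with iodine cis to C1 (Z) and leaves C1 untouched.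

Step 11
Reactants: 16 Z-iodo allylic alcohol
Product: 17 (2E,5S,6Z)-tert-butyl({7-iodo-1-[(4-methoxybenzyl)oxy]-3-methyl-9-(2-methyl-1,3-dioxolan-2-yl)-6-(propan-2-yl)nona-2,6-dien-5-yl}oxy)dimethylsilane
Conditions: TBSOTf, 2,6-lutidine, CH2Cl2, −78 °C→0 °C
Reagents that add atoms: tert-butyldimethylsilyl trifluoromethanesulfonate, CC(C)(C)[Si](C)(C)OS(=O)(=O)C(F)(F)F
Why: Silyl triflate with a hindered pyridine base silylates the crowded secondary C1 hydroxyl at low temperature, where the dioxolane and the benzylic ether are stable.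

Step 12
Reactants: 17 silyl ether
Product: 18 (2E,5S,6Z)-5-[(tert-butyldimethylsilyl)oxy]-7-iodo-3-methyl-9-(2-methyl-1,3-dioxolan-2-yl)-6-(propan-2-yl)nona-2,6-dien-1-ol
Conditions: DDQ, CH2Cl2/pH 7 phosphate buffer (10:1), 0 °C
Reagents that add atoms: none
Why: Oxidative cleavage of the 4-methoxybenzyl ether by DDQ frees the C5 allylic alcohol while the silyl ether, ketal and alkenyl iodide stay intact.

Step 13
Reactants: 18 Z-alkenyl iodide with free C5 allylic alcohol
Product: 20 2-[(1R,4S)-4-[(tert-butyldimethylsilyl)oxy]-1-methyl-2-[2-(2-methyl-1,3-dioxolan-2-yl)ethyl]-3-(propan-2-yl)cyclopent-2-en-1-yl]acetaldehyde, via enol 19 (not isolated)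
Conditions: Pd2(dba)3·CHCl3 (5 mol %), enantiopure BINAP (12 mol %, of the sense that gives 20), Ag3PO4 (2 equiv), DMA, 80 °C
Reagents that add atoms: none
Why: Zerovalent palladium carrying BINAP inserts into the C9–I bond, Ag3PO4 removes iodide so that the cationic, still chelated alkenylpalladium binds the C3=C4 alkene and inserts syn to form C3–C9, and the resulting C4–palladium species, which has no hydrogen on quaternary C3, can only eliminate a hydride from C5 to give enol 19, which tautomerises to the aldehyde. The closest known reaction types are the silver-promoted asymmetric intramolecular Heck cyclisation that builds all-carbon quaternary centres and the Heck reaction of allylic alcohols that ends in a carbonyl group. Ring A closes in the 5-exo-trig mode, with C9=C10 remaining inside the new ring as in cyclisations of ortho-substituted aryl halides. The new stereocentre C3 is set by the BINAP enantiomer, which selects the alkene face in the insertion, with the C1 silyl ether (expected to lie trans to the palladium-bearing C4 arm) as a secondary bias, so that C3–CH3 should end cis to C1–O. The step needs 5-exo over 6-endo insertion, secured by the three-atom tether and the Z geometry that holds palladium cis to C1, and one-way elimination, secured by quaternary C3; the ketal, silyl ether and tetrasubstituted alkene are spectators.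

Step 14
Reactants: 20 ketal aldehyde
Product: 21 2-[(1R,4S)-4-[(tert-butyldimethylsilyl)oxy]-1-methyl-2-(3-oxobutyl)-3-(propan-2-yl)cyclopent-2-en-1-yl]acetaldehyde
Conditions: pyridinium p-toluenesulfonate (0.2 equiv), acetone/H2O (9:1), 50 °C
Reagents that add atoms: water, O
Why: Mild acid-catalysed ketal hydrolysis frees the C6 methyl ketone at an acidity that the secondary silyl ether and the aldehyde tolerate.

Step 15
Reactants: 21 keto-aldehyde
Product: 22 (2S,6S,8aR)-2-[(tert-butyldimethylsilyl)oxy]-6-hydroxy-6,8a-dimethyl-3-(propan-2-yl)-1,2,4,5,6,8a-hexahydroazulen-7(8H)-one (labels: 1S,3R,6S; C5 ketone, C6 tertiary alcohol)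
Conditions: (5aS,10bR)-2-(pentafluorophenyl)-5a,10b-dihydro-4H,6H-indeno[2,1-b][1,2,4]triazolo[4,3-d][1,4]oxazin-2-ium tetrafluoroborate (15 mol %), Et3N (15 mol %), toluene, rt
Reagents that add atoms: none
Why: Proposed new method: the carbene formed from the triazolium salt adds to the C5 aldehyde, proton transfer gives the acyl-anion equivalent (hydroxy-enamine), this adds to the C6 ketone in a 7-exo-trig closure of ring B, and loss of the carbene gives the ketol; the closest known reaction type is the carbene-catalysed intramolecular crossed aldehyde–ketone benzoin cyclisation, established for five- and six-membered ketols, and the extension to a seven-membered ring is supported by the vicinal C4 and C8 arms on the rigid cyclopentene, which hold the two carbonyls close as an ortho-disubstituted arene does; the chiral triazolium is expected to select the ketone face so that C6–OH ends cis to C3–CH3 (6S), with quaternary C3 as a substrate bias.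

Step 16
Reactants: 23 angelic acid
Product: 24 (Z)-2-methylbut-2-enoic 2,4,6-trichlorobenzoic anhydride
Conditions: 2,4,6-trichlorobenzoyl chloride, Et3N, toluene, 0 °C→rt; filtered under argon; filtrate kept as a toluene stock solution at −20 °C, one batch sized for steps 17 and 19
Reagents that add atoms: 2,4,6-trichlorobenzoyl chloride, O=C(Cl)c1c(Cl)cc(Cl)cc1Cl
Why: Yamaguchi mixed-anhydride formation by acylation of the triethylammonium carboxylate with the aroyl chloride proceeds at or below room temperature without a nucleophilic catalyst, so the Z alkene of the angeloyl group should be kept.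

Step 17
Reactants: 22 ketol; 24 (Z)-2-methylbut-2-enoic 2,4,6-trichlorobenzoic anhydride
Product: 26 (2S,6S,8aR)-2-[(tert-butyldimethylsilyl)oxy]-6,8a-dimethyl-7-oxo-3-(propan-2-yl)-1,2,4,5,6,7,8,8a-octahydroazulen-6-yl (Z)-2-methylbut-2-enoate, via lithium alkoxide 25 (not isolated)
Conditions: 22, LiN(SiMe3)2 (1.0 equiv), THF, −78 °C; then 24 (toluene solution), −78 °C→0 °C
Reagents that add atoms: none
Why: O-Acylation of a tertiary lithium alkoxide by a Yamaguchi-type mixed anhydride occurs at the unhindered angeloyl carbonyl, and the absence of nucleophilic amine catalysts and heat should keep the Z alkene and avoid α-ketol rearrangement.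

Step 18
Reactants: 26 C6 angelate silyl ether
Product: 27 (2S,6S,8aR)-2-hydroxy-6,8a-dimethyl-7-oxo-3-(propan-2-yl)-1,2,4,5,6,7,8,8a-octahydroazulen-6-yl (Z)-2-methylbut-2-enoate
Conditions: HF·pyridine, pyridine, THF, 0 °C→rt
Reagents that add atoms: none
Why: Buffered fluoride desilylation removes the secondary silyl ether without the basic conditions that could cleave or isomerise the angelate.

Step 19
Reactants: 27 C1 alcohol; 24 (Z)-2-methylbut-2-enoic 2,4,6-trichlorobenzoic anhydride
Product: 28 CNP0193302.1, (2S,6S,8aR)-6,8a-dimethyl-7-oxo-3-(propan-2-yl)-1,2,4,5,6,7,8,8a-octahydroazulene-2,6-diyl bis[(Z)-2-methylbut-2-enoate]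
Conditions: 24 (toluene solution, 3 equiv), Et3N (3 equiv), toluene, 75 °C
Reagents that add atoms: none
Why: Yamaguchi-type esterification with the preformed 2,4,6-trichlorobenzoyl mixed anhydride, run without DMAP in warm toluene, acylates hindered secondary alcohols at the angeloyl carbonyl with retention of the Z alkene, and acylation at oxygen leaves C1 unchanged.

**Compound list**

1 | but-3-yn-1-ol | C#CCCO | starting material
2 | tert-butyl(but-3-yn-1-yloxy)dimethylsilane | C#CCCO[Si](C)(C)C(C)(C)C | intermediate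
3 | (E)-{4-[(tert-butyldimethylsilyl)oxy]-2-methylbut-1-en-1-yl}dimethylalane (not isolated) | C/C(CCO[Si](C)(C)C(C)(C)C)=C\[Al](C)C | intermediate
4 | (E)-5-[(tert-butyldimethylsilyl)oxy]-3-methylpent-2-en-1-ol | C/C(CCO[Si](C)(C)C(C)(C)C)=C\CO | intermediate
5 | (E)-tert-butyl({5-[(4-methoxybenzyl)oxy]-3-methylpent-3-en-1-yl}oxy)dimethylsilane | C/C(CCO[Si](C)(C)C(C)(C)C)=C\COCc1ccc(OC)cc1 | intermediate
6 | (E)-5-[(4-methoxybenzyl)oxy]-3-methylpent-3-en-1-ol | C/C(CCO)=C\COCc1ccc(OC)cc1 | intermediate
7 | (E)-5-[(4-methoxybenzyl)oxy]-3-methylpent-3-enal | C/C(CC=O)=C\COCc1ccc(OC)cc1 | intermediate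
8 | hex-5-yn-2-one | CC(=O)CCC#C | starting material
9 | 2-(but-3-yn-1-yl)-2-methyl-1,3-dioxolane | CC1(CCC#C)OCCO1 | intermediate
10 | [4-(2-methyl-1,3-dioxolan-2-yl)but-1-yn-1-yl]lithium (not isolated) | CC1(CCC#C[Li])OCCO1 | intermediate
11 | racemic (E)-1-[(4-methoxybenzyl)oxy]-3-methyl-9-(2-methyl-1,3-dioxolan-2-yl)non-2-en-6-yn-5-ol | CC1(CCC#CC(O)C/C(C)=C/COCc2ccc(OC)cc2)OCCO1 | intermediate
12 | (E)-1-[(4-methoxybenzyl)oxy]-3-methyl-9-(2-methyl-1,3-dioxolan-2-yl)non-2-en-6-yn-5-one | CC1(CCC#CC(=O)C/C(C)=C/COCc2ccc(OC)cc2)OCCO1 | intermediate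
13 | (2E,5S)-1-[(4-methoxybenzyl)oxy]-3-methyl-9-(2-methyl-1,3-dioxolan-2-yl)non-2-en-6-yn-5-ol | CC1(CCC#C[C@@H](O)C/C(C)=C/COCc2ccc(OC)cc2)OCCO1 | intermediate
14 | isopropylmagnesium chloride | CC(C)[Mg]Cl | starting material
15 | cyclic alkenylmagnesium alkoxide, five-membered ring O–Mg–C9=C10–C1 (not isolated) | CC1(CC/C2=C(\C(C)C)[C@H](C/C(C)=C/COCc3ccc(OC)cc3)O[Mg]2)OCCO1 | intermediate
16 | (2E,5S,6Z)-7-iodo-1-[(4-methoxybenzyl)oxy]-3-methyl-9-(2-methyl-1,3-dioxolan-2-yl)-6-(propan-2-yl)nona-2,6-dien-5-ol | CC1(CC/C(I)=C(\C(C)C)[C@@H](O)C/C(C)=C/COCc2ccc(OC)cc2)OCCO1 | intermediate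
17 | (2E,5S,6Z)-tert-butyl({7-iodo-1-[(4-methoxybenzyl)oxy]-3-methyl-9-(2-methyl-1,3-dioxolan-2-yl)-6-(propan-2-yl)nona-2,6-dien-5-yl}oxy)dimethylsilane | CC1(CC/C(I)=C(\C(C)C)[C@@H](O[Si](C)(C)C(C)(C)C)C/C(C)=C/COCc2ccc(OC)cc2)OCCO1 | intermediate
18 | (2E,5S,6Z)-5-[(tert-butyldimethylsilyl)oxy]-7-iodo-3-methyl-9-(2-methyl-1,3-dioxolan-2-yl)-6-(propan-2-yl)nona-2,6-dien-1-ol | CC1(CC/C(I)=C(\C(C)C)[C@@H](O[Si](C)(C)C(C)(C)C)C/C(C)=C/CO)OCCO1 | intermediate
19 | enol of aldehyde 20, C4=C5–OH (not isolated) | CC1(CCC2=C(C(C)C)[C@@H](O[Si](C)(C)C(C)(C)C)C[C@]2(C)C=CO)OCCO1 | intermediate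
20 | 2-[(1R,4S)-4-[(tert-butyldimethylsilyl)oxy]-1-methyl-2-[2-(2-methyl-1,3-dioxolan-2-yl)ethyl]-3-(propan-2-yl)cyclopent-2-en-1-yl]acetaldehyde | CC1(CCC2=C(C(C)C)[C@@H](O[Si](C)(C)C(C)(C)C)C[C@]2(C)CC=O)OCCO1 | intermediate
21 | 2-[(1R,4S)-4-[(tert-butyldimethylsilyl)oxy]-1-methyl-2-(3-oxobutyl)-3-(propan-2-yl)cyclopent-2-en-1-yl]acetaldehyde | CC(=O)CCC1=C(C(C)C)[C@@H](O[Si](C)(C)C(C)(C)C)C[C@]1(C)CC=O | intermediate
22 | (2S,6S,8aR)-2-[(tert-butyldimethylsilyl)oxy]-6-hydroxy-6,8a-dimethyl-3-(propan-2-yl)-1,2,4,5,6,8a-hexahydroazulen-7(8H)-one | CC(C)(C)[Si](C)(C)O[C@H]1C[C@]2(C)CC(=O)[C@@](C)(O)CCC2=C1C(C)C | intermediate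
23 | angelic acid, (Z)-2-methylbut-2-enoic acid | C/C=C(/C)C(=O)O | starting material
24 | (Z)-2-methylbut-2-enoic 2,4,6-trichlorobenzoic anhydride | C/C=C(/C)C(=O)OC(=O)c1c(Cl)cc(Cl)cc1Cl | intermediate
25 | lithium C6 alkoxide of 22 (not isolated) | CC(C)(C)[Si](C)(C)O[C@H]1C[C@]2(C)CC(=O)[C@@](C)([O-])CCC2=C1C(C)C.[Li+] | intermediate
26 | (2S,6S,8aR)-2-[(tert-butyldimethylsilyl)oxy]-6,8a-dimethyl-7-oxo-3-(propan-2-yl)-1,2,4,5,6,7,8,8a-octahydroazulen-6-yl (Z)-2-methylbut-2-enoate | CC(C)(C)[Si](C)(C)O[C@H]1C[C@]2(C)CC(=O)[C@@](C)(OC(=O)/C(C)=C\C)CCC2=C1C(C)C | intermediate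
27 | (2S,6S,8aR)-2-hydroxy-6,8a-dimethyl-7-oxo-3-(propan-2-yl)-1,2,4,5,6,7,8,8a-octahydroazulen-6-yl (Z)-2-methylbut-2-enoate | O[C@H]1C[C@]2(C)CC(=O)[C@@](C)(OC(=O)/C(C)=C\C)CCC2=C1C(C)C | intermediate
28 | CNP0193302.1, (2S,6S,8aR)-6,8a-dimethyl-7-oxo-3-(propan-2-yl)-1,2,4,5,6,7,8,8a-octahydroazulene-2,6-diyl bis[(Z)-2-methylbut-2-enoate] | C/C=C(/C)C(=O)O[C@H]1C[C@]2(C)CC(=O)[C@@](C)(OC(=O)/C(C)=C\C)CCC2=C1C(C)C | target

**Step count**

Total steps: 19. Longest linear sequence: 17 steps (steps 1–5, 7–15 and 17–19, from but-3-yn-1-ol).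

**Steps most likely to fail**

1. Step 15 (carbene-catalysed closure of ring B). The acyl-anion equivalent may add too slowly across the seven-membered transition state, so that base-mediated aldol closure of a six-membered ring (C7 onto C5) or aldehyde self-condensation takes over; the ketone face may also be chosen poorly. The fallback sets out from keto-aldehyde 21: reductive ketyl coupling of aldehyde and ketone with SmI2 (THF, t-BuOH, −78 °C) should give the cis-5,6-diol F1, and selective oxidation of its secondary C5 hydroxyl (Dess–Martin periodinane, NaHCO3, CH2Cl2, 0 °C) comes back to the route at ketol 22. C6 would then rest on substrate control, and an unwanted C6 epimer would be removed at the diol stage.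

2. Step 13 (asymmetric Heck cyclisation). Oxidative addition and insertion at the crowded tetrasubstituted alkenyl iodide may be slow, which would allow protodeiodination or palladium-alkoxide oxidation of the allylic alcohol, and the ligand may not override the C1 bias in choosing the alkene face. The fallback sets out from iodide 18: MnO2 (CH2Cl2, rt) should oxidise the allylic alcohol to the enal F2, and Bu3SnH with AIBN (benzene, 80 °C, slow addition) should then generate the C9 alkenyl radical, which closes ring A by 5-exo-trig conjugate addition to C3; reduction of the α-formyl radical by the stannane comes back to the route at aldehyde 20. C3 would then rest on the C1 silyl ether alone, and epimers would be separated.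

3. Step 10 (anti-carbomagnesiation with a secondary alkyl Grignard reagent). Hydride transfer from the isopropyl group or sluggish carbometalation may leave the alkyne reduced or unreacted, and excess iodine may engage the C3=C4 alkene with the C1 alkoxide. The fallback sets out from propargylic alcohol 13: isopropenylmagnesium bromide (THF–toluene, reflux, no copper salt), followed by I2, should give the iodo-triene F3 by the same alkoxide-directed anti-addition, and diimide reduction (2-nitrobenzenesulfonyl hydrazide, Et3N, CH2Cl2, rt) of the 1,1-disubstituted alkene comes back to the route at iodide 16.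

**Further compounds**

F1 | step 15 | cis-5,6-diol of the hydroazulene, C5 and C6 hydroxyls on the face of the C3 methyl group, C1 silyl ether | CC(C)(C)[Si](C)(C)O[C@H]1C[C@]2(C)C[C@@H](O)[C@@](C)(O)CCC2=C1C(C)C
F2 | step 13 | (2E,5S,6Z)-5-[(tert-butyldimethylsilyl)oxy]-7-iodo-3-methyl-9-(2-methyl-1,3-dioxolan-2-yl)-6-(propan-2-yl)nona-2,6-dienal | CC1(CC/C(I)=C(\C(C)C)[C@@H](O[Si](C)(C)C(C)(C)C)C/C(C)=C/C=O)OCCO1
F3 | step 10 | (2E,5S,6Z)-7-iodo-1-[(4-methoxybenzyl)oxy]-3-methyl-9-(2-methyl-1,3-dioxolan-2-yl)-6-(prop-1-en-2-yl)nona-2,6-dien-5-ol | CC1(CC/C(I)=C(\C(C)=C)[C@@H](O)C/C(C)=C/COCc2ccc(OC)cc2)OCCO1
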